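**Retrosynthetic overview**

- Feature: in ring C (chroman-4-one numbering) C6 carries the diaryl ether oxygen between C7 (lactone oxygen) and C5 (methyl), and the C7 and C8a oxygens are meta. A vinylketene plus an alkoxyalkyne gives exactly this resorcinol pattern, so the crowded C6–O–aryl bond enters as an enol ether oxygen with no aryl–oxygen coupling.
- Disconnections, last to first: ring A C3–CHO (formylation); ring B lactone C(=O)–O7 (carbodiimide closure of the free acid); ring D C4–C4a and O1–C2 (Friedel–Crafts acylation, oxa-Michael); ring C bonds C4a–C5, C7–C8, C8a–C4a and C6–C7 (photochemical benzannulation of a diazo enone with ethoxyacetylene).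
- The diazo enone comes from methyl orsellinate (ring A) and an (E)-3-bromo-2-methylacrylate made from methacrylic acid.
- Ring order: A (bought), C (benzannulation), D (chromanone), B (seven-membered lactone); the formyl group is placed last.
- End-game design: the new phenol is capped and ring D is acylated while ring C is still a resorcinol diether (far more reactive than ring A). The lactone is closed only from the free acid, because transesterification of a methyl ester to an aryl ester is uphill.

Key step: step 8

Remark: ring C and ring D atoms are numbered as in chroman-4-one (O1, C2, C3, C4, C4a, C5–C8, C8a) and ring A as a benzoate (C1 bears the carboxyl carbon). The target has no stereocentre, so the only stereochemical element on the way is the E geometry of the enol ether. Compounds 1, 3, 11 and 18 are taken as commercial (11 as a hexane solution).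

**Route**

Step 1
Reactants: 1 methyl orsellinate (methyl 2,4-dihydroxy-6-methylbenzoate)
Product: 2 methyl 2-hydroxy-4-methoxy-6-methylbenzoate
Conditions: MeI (1.05 equiv), K2CO3, acetone, reflux
Reagents that add atoms: iodomethane CI
Why: Williamson methylation takes the free 4-hydroxyl, because the 2-hydroxyl is hydrogen-bonded to the ester carbonyl and much less nucleophilic.

Step 2
Reactants: 3 methacrylic acid
Product: 4 2,3-dibromo-2-methylpropanoic acid (racemic)
Conditions: Br2, CH2Cl2, 0 → 20 °C
Reagents that add atoms: bromine BrBr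
Why: Electrophilic anti addition of bromine to the 1,1-disubstituted alkene is straightforward.

Step 3
Reactants: 4 2,3-dibromo-2-methylpropanoic acid
Product: 5 (E)-3-bromo-2-methylprop-2-enoic acid
Conditions: KOH, EtOH, 0 → 78 °C; then aq. HCl; recrystallisation
Reagents that add atoms: none
Why: Base-induced anti elimination of HBr (E2) from the carboxylate removes the tertiary bromide and a CH2Br hydrogen; the E acid (bromine trans to the carboxyl group) is expected to predominate and is secured by crystallisation.

Step 4
Reactants: 5 (E)-3-bromo-2-methylprop-2-enoic acid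
Product: 6 tert-butyl (E)-3-bromo-2-methylprop-2-enoate
Conditions: t-BuOC(=NH)CCl3, BF3·OEt2 (cat.), CH2Cl2–cyclohexane, 20 °C
Reagents that add atoms: tert-butyl 2,2,2-trichloroacetimidate CC(C)(C)OC(=N)C(Cl)(Cl)Cl
Why: Acid-catalysed tert-butyl transfer from the imidate esterifies the acid without touching the bromoalkene, and gives an ester that can later be cleaved beside the methyl benzoate.

Step 5
Reactants: 2 methyl 2-hydroxy-4-methoxy-6-methylbenzoate; 6 tert-butyl (E)-3-bromo-2-methylprop-2-enoate
Product: 7 methyl 2-{[(E)-3-tert-butoxy-2-methyl-3-oxoprop-1-enyl]oxy}-4-methoxy-6-methylbenzoate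
Conditions: Cs2CO3, CuI (10 mol %), N,N-dimethylglycine (20 mol %), dioxane, 90 °C
Reagents that add atoms: none
Why: CuI-catalysed Ullmann-type O-vinylation of the phenoxide by the β-bromoacrylate, backed by uncatalysed addition–elimination at the β-carbon that gives the same product, proceeds with retention of the E geometry; both esters are inert to anhydrous carbonate.

Step 6
Reactants: 7 methyl 2-{[(E)-3-tert-butoxy-2-methyl-3-oxoprop-1-enyl]oxy}-4-methoxy-6-methylbenzoate
Product: 8 (E)-3-[5-methoxy-2-(methoxycarbonyl)-3-methylphenoxy]-2-methylprop-2-enoic acid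
Conditions: CF3CO2H, CH2Cl2, 20 °C
Reagents that add atoms: none
Why: Acidolysis of the tert-butyl ester by loss of isobutene leaves the methyl ester and the β-aryloxyacrylate, whose acceptor-substituted enol ether resists protonation.

Step 7
Reactants: 8 (E)-3-[5-methoxy-2-(methoxycarbonyl)-3-methylphenoxy]-2-methylprop-2-enoic acid
Product: 10 methyl 2-[(E)-4-diazo-2-methyl-3-oxobut-1-enyloxy]-4-methoxy-6-methylbenzoate, via acid chloride 9 (not isolated)
Conditions: (COCl)2, DMF (cat.), CH2Cl2, 0 → 20 °C; evaporate; CH2N2 (3 equiv), Et2O, 0 °C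
Reagents that add atoms: diazomethane C=[N+]=[N-]
Why: Acylation of diazomethane by the acid chloride (Arndt–Eistert-type diazoketone synthesis), with a second equivalent taking up HCl; the trisubstituted, donor-substituted double bond is a poor dipolarophile, so pyrazoline formation should not compete.

Step 8
Reactants: 10 methyl 2-[(E)-4-diazo-2-methyl-3-oxobut-1-enyloxy]-4-methoxy-6-methylbenzoate; 11 ethoxyacetylene
Product: 16 methyl 2-(4-ethoxy-2-hydroxy-6-methylphenoxy)-4-methoxy-6-methylbenzoate, via aryloxyvinylketene 12 (not isolated), via 4-alkenylcyclobutenone 13 (not isolated), via dienylketene 14 (not isolated), via cyclohexa-2,4-dienone 15 (not isolated)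
Conditions: 11 (4 equiv), hν (254 nm, low-pressure Hg lamps, quartz), ClCH2CH2Cl, 20 °C; then 80 °C (sealed tube)
Reagents that add atoms: none
Why: Light expels N2 from 10 and the alkenyl group shifts to the carbene carbon (Wolff rearrangement) to give vinylketene 12, which adds ethoxyacetylene in a [2+2] cycloaddition to cyclobutenone 13, and this opens in a four-electron electrocyclic step to dienylketene 14. Ring C closes by six-electron electrocyclisation of 14 (bond C6–C7) to dienone 15, which tautomerises to phenol 16; this is the Danheiser benzannulation in its photochemical Wolff variant with an alkoxyalkyne. The sequence forms C4a–C5 (1,2-shift), C7–C8 and C8a–C4a ([2+2]) and C6–C7 (ring closure), the former diazo carbon becoming C4a and the former ketone carbon C7. No stereocentre survives, since the sp3 carbons of 13 and 15 are lost on aromatisation. The required regiochemistry, ethoxy meta to the new hydroxyl, follows from the polarisation of the alkoxyalkyne, whose nucleophilic CH carbon bonds to the ketene carbonyl carbon. An excess of 11 lets the cycloaddition outrun dimerisation of 12 and its capture by the product phenol, and the E enol ether keeps the aryloxy group on the outside of the closing triene.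

Step 9
Reactants: 16 methyl 2-(4-ethoxy-2-hydroxy-6-methylphenoxy)-4-methoxy-6-methylbenzoate
Product: 17 methyl 2-(4-ethoxy-2-methoxy-6-methylphenoxy)-4-methoxy-6-methylbenzoate
Conditions: MeI, K2CO3, acetone, reflux
Reagents that add atoms: iodomethane CI
Why: Williamson methylation caps the C7 oxygen as a para-directing ether, so the next step cannot begin with O-acylation and a hydroxyl-directed attack at C8.

Step 10
Reactants: 17 methyl 2-(4-ethoxy-2-methoxy-6-methylphenoxy)-4-methoxy-6-methylbenzoate; 18 3-methylbut-2-enoyl chloride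
Product: 19 methyl 2-[4-ethoxy-6-methoxy-2-methyl-3-(3-methylbut-2-enoyl)phenoxy]-4-methoxy-6-methylbenzoate
Conditions: AlCl3, CH2Cl2, −20 → 0 °C
Reagents that add atoms: none
Why: Friedel–Crafts acylation should go to C4a (para to the C7 methoxy group, ortho to the C8a ethoxy group, next to the C5 methyl) as in acylations of orcinol dialkyl ethers, while C8 between the two alkoxy groups is shielded and ring A is deactivated by its ester.

Step 11
Reactants: 19 methyl 2-[4-ethoxy-6-methoxy-2-methyl-3-(3-methylbut-2-enoyl)phenoxy]-4-methoxy-6-methylbenzoate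
Product: 21 4-hydroxy-2-[(7-hydroxy-2,2,5-trimethyl-4-oxo-3,4-dihydro-2H-chromen-6-yl)oxy]-6-methylbenzoic acid, via hydroxy enone acid 20 (not isolated)
Conditions: BBr3 (excess), CH2Cl2, −78 → 20 °C; H2O; then NaOAc, EtOH–H2O, 50 °C
Reagents that add atoms: none
Why: BBr3 cleaves the three aryl alkyl ethers and, by bromide attack at the O-methyl carbon, the hindered methyl ester; on buffering the freed C8a phenol adds 6-endo to the enone (oxa-Michael) to close ring D, the C7 phenol being para to the acyl group and unable to cyclise.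

Step 12
Reactants: 21 4-hydroxy-2-[(7-hydroxy-2,2,5-trimethyl-4-oxo-3,4-dihydro-2H-chromen-6-yl)oxy]-6-methylbenzoic acid
Product: 22 deformylmollicellin A (the depsidone in which the ring A carboxyl is lactonised onto the C7 oxygen; the target without its formyl group)
Conditions: DCC, THF–CH2Cl2 (high dilution), 20 °C
Reagents that add atoms: none
Why: Carbodiimide activation of the acid and intramolecular attack by the C7 phenol, the only hydroxyl within reach, close the seven-membered ring B (depsidone lactonisation); the ring A hydroxyl is para to the carboxyl and could react only between molecules, which dilution suppresses.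

Step 13
Reactants: 22 deformylmollicellin A
Product: 23 Mollicellin A
Conditions: Cl2CHOCH3, TiCl4, CH2Cl2, −10 → 0 °C; then aq. HCl
Reagents that add atoms: dichloromethyl methyl ether COC(Cl)Cl (formyl carbon); water O (formyl oxygen, on hydrolysis)
Why: Rieche formylation directed by the titanium phenoxide should enter ring A ortho to the free hydroxyl at C3, the less hindered site flanked by two oxygens, while ring C is deactivated by the chromanone carbonyl and the lactone.

**Compound list**

1 | methyl orsellinate (methyl 2,4-dihydroxy-6-methylbenzoate) | Cc1cc(O)cc(O)c1C(=O)OC | starting material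
2 | methyl 2-hydroxy-4-methoxy-6-methylbenzoate | Cc1cc(OC)cc(O)c1C(=O)OC | intermediate
3 | methacrylic acid | CC(=C)C(=O)O | starting material
4 | 2,3-dibromo-2-methylpropanoic acid (racemic) | CC(Br)(CBr)C(=O)O | intermediate
5 | (E)-3-bromo-2-methylprop-2-enoic acid | Br/C=C(\C)C(=O)O | intermediate
6 | tert-butyl (E)-3-bromo-2-methylprop-2-enoate | Br/C=C(\C)C(=O)OC(C)(C)C | intermediate
7 | methyl 2-{[(E)-3-tert-butoxy-2-methyl-3-oxoprop-1-enyl]oxy}-4-methoxy-6-methylbenzoate | Cc1cc(OC)cc(O/C=C(\C)C(=O)OC(C)(C)C)c1C(=O)OC | intermediate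
8 | (E)-3-[5-methoxy-2-(methoxycarbonyl)-3-methylphenoxy]-2-methylprop-2-enoic acid | Cc1cc(OC)cc(O/C=C(\C)C(=O)O)c1C(=O)OC | intermediate
9 | (E)-3-[5-methoxy-2-(methoxycarbonyl)-3-methylphenoxy]-2-methylprop-2-enoyl chloride | Cc1cc(OC)cc(O/C=C(\C)C(=O)Cl)c1C(=O)OC | intermediate
10 | methyl 2-[(E)-4-diazo-2-methyl-3-oxobut-1-enyloxy]-4-methoxy-6-methylbenzoate | Cc1cc(OC)cc(O/C=C(\C)C(=O)C=[N+]=[N-])c1C(=O)OC | intermediate
11 | ethoxyacetylene | C#COCC | starting material
12 | aryloxyvinylketene: methyl 4-methoxy-2-methyl-6-[(E)-2-methyl-4-oxobuta-1,3-dienyloxy]benzoate | Cc1cc(OC)cc(O/C=C(\C)C=C=O)c1C(=O)OC | intermediate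
13 | 4-alkenylcyclobutenone: methyl 2-{[(E)-2-(2-ethoxy-4-oxocyclobut-2-enyl)prop-1-enyl]oxy}-4-methoxy-6-methylbenzoate (racemic) | CCOC1=CC(=O)C1/C(C)=C/Oc1cc(OC)cc(C)c1C(=O)OC | intermediate
14 | dienylketene: methyl 2-{[(1E,3E)-4-ethoxy-2-methyl-6-oxohexa-1,3,5-trienyl]oxy}-4-methoxy-6-methylbenzoate | O=C=C/C(OCC)=C\C(C)=C\Oc1cc(OC)cc(C)c1C(=O)OC | intermediate
15 | cyclohexa-2,4-dienone: methyl 2-[(4-ethoxy-6-methyl-2-oxocyclohexa-3,5-dienyl)oxy]-4-methoxy-6-methylbenzoate (racemic) | CCOC1=CC(=O)C(Oc2cc(OC)cc(C)c2C(=O)OC)C(C)=C1 | intermediate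
16 | methyl 2-(4-ethoxy-2-hydroxy-6-methylphenoxy)-4-methoxy-6-methylbenzoate | Cc1cc(OC)cc(Oc2c(C)cc(OCC)cc2O)c1C(=O)OC | intermediate
17 | methyl 2-(4-ethoxy-2-methoxy-6-methylphenoxy)-4-methoxy-6-methylbenzoate | Cc1cc(OC)cc(Oc2c(C)cc(OCC)cc2OC)c1C(=O)OC | intermediate
18 | 3-methylbut-2-enoyl chloride | CC(C)=CC(=O)Cl | starting material
19 | methyl 2-[4-ethoxy-6-methoxy-2-methyl-3-(3-methylbut-2-enoyl)phenoxy]-4-methoxy-6-methylbenzoate | Cc1cc(OC)cc(Oc2c(C)c(C(=O)C=C(C)C)c(OCC)cc2OC)c1C(=O)OC | intermediate
20 | 2-[4,6-dihydroxy-2-methyl-3-(3-methylbut-2-enoyl)phenoxy]-4-hydroxy-6-methylbenzoic acid | Cc1cc(O)cc(Oc2c(C)c(C(=O)C=C(C)C)c(O)cc2O)c1C(=O)O | intermediate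
21 | 4-hydroxy-2-[(7-hydroxy-2,2,5-trimethyl-4-oxo-3,4-dihydro-2H-chromen-6-yl)oxy]-6-methylbenzoic acid | Cc1cc(O)cc(Oc2c(C)c3C(=O)CC(C)(C)Oc3cc2O)c1C(=O)O | intermediate
22 | deformylmollicellin A (depsidone lactone of 21) | Cc1cc(O)cc2c1C(=O)Oc1cc3c(c(C)c1O2)C(=O)CC(C)(C)O3 | intermediate
23 | Mollicellin A | Cc1cc(O)c(C=O)c2c1C(=O)Oc1cc3c(c(C)c1O2)C(=O)CC(C)(C)O3 | target

**Step count**

Total: 13 steps. Longest linear sequence: 12 steps (3 → 23, steps 2–13); 10 steps from methyl orsellinate.

**Steps most likely to fail**

Step 8. Competing photochemistry of the aryl enol ether chromophore, dimerisation of ketene 12, or its capture by the product phenol could leave little of 16. The fallback sets out from 2 and returns at 21; it makes the diaryl ether by aryl–oxygen coupling, at the price of the hindered coupling the main route avoids. 3,5-Dimethoxytoluene, I2, mCPBA and TsOH give the symmetric salt bis(2,4-dimethoxy-6-methylphenyl)iodonium tosylate F1. Phenol 2 is O-arylated with it (t-BuOK, THF, 40 °C, no metal) to methyl 2-(2,4-dimethoxy-6-methylphenoxy)-4-methoxy-6-methylbenzoate F2. Acylation with 18 under the conditions of step 10 gives methyl 2-[4,6-dimethoxy-2-methyl-3-(3-methylbut-2-enoyl)phenoxy]-4-methoxy-6-methylbenzoate F3, and BBr3 then NaOAc as in step 11 takes it through 20 to 21.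

Step 11. Addition of HBr to the enone and its oligomerisation under the strong Lewis acid, incomplete cleavage of the hindered ester, or loss of CO2 from the electron-rich acid could erode the step. The fallback sets out from 19 and returns at 21; ring D is closed before the global dealkylation. BCl3 (CH2Cl2, −78 → 0 °C) removes only the ethyl group next to the ketone through the chelate, giving methyl 2-[4-hydroxy-6-methoxy-2-methyl-3-(3-methylbut-2-enoyl)phenoxy]-4-methoxy-6-methylbenzoate F4. NaOAc in EtOH closes this to methyl 4-methoxy-2-[(7-methoxy-2,2,5-trimethyl-4-oxo-3,4-dihydro-2H-chromen-6-yl)oxy]-6-methylbenzoate F5. BBr3 then cleaves the two methyl ethers and the methyl ester of the robust chromanone to give 21.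

Step 13. The electrophile may enter ring A at C5 (ortho to the hydroxyl, para to the ether oxygen) instead of C3, giving poor positional selectivity. The fallback sets out from 22 and returns at 23; the competing position is blocked first. NBS (1 equiv, CH2Cl2, 0 °C) brominates C5 to give 5-bromodeformylmollicellin A F6 (ring A benzoate numbering). Formylation as in step 13 can then only enter C3, giving 5-bromomollicellin A F7. Hydrodebromination with Pd(OAc)2, PPh3, HCO2H and Et3N in DMF at 60 °C gives 23.

**Further compounds**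

F1 | step 8 | bis(2,4-dimethoxy-6-methylphenyl)iodonium 4-methylbenzenesulfonate | Cc1cc(OC)cc(OC)c1[I+]c1c(C)cc(OC)cc1OC.Cc1ccc(cc1)S(=O)(=O)[O-]
F2 | step 8 | methyl 2-(2,4-dimethoxy-6-methylphenoxy)-4-methoxy-6-methylbenzoate | Cc1cc(OC)cc(Oc2c(C)cc(OC)cc2OC)c1C(=O)OC
F3 | step 8 | methyl 2-[4,6-dimethoxy-2-methyl-3-(3-methylbut-2-enoyl)phenoxy]-4-methoxy-6-methylbenzoate | Cc1cc(OC)cc(Oc2c(C)c(C(=O)C=C(C)C)c(OC)cc2OC)c1C(=O)OC
F4 | step 11 | methyl 2-[4-hydroxy-6-methoxy-2-methyl-3-(3-methylbut-2-enoyl)phenoxy]-4-methoxy-6-methylbenzoate | Cc1cc(OC)cc(Oc2c(C)c(C(=O)C=C(C)C)c(O)cc2OC)c1C(=O)OC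
F5 | step 11 | methyl 4-methoxy-2-[(7-methoxy-2,2,5-trimethyl-4-oxo-3,4-dihydro-2H-chromen-6-yl)oxy]-6-methylbenzoate | Cc1cc(OC)cc(Oc2c(C)c3C(=O)CC(C)(C)Oc3cc2OC)c1C(=O)OC
F6 | step 13 | 5-bromodeformylmollicellin A (bromine on ring A between the hydroxyl and the methyl group) | Cc1c(Br)c(O)cc2c1C(=O)Oc1cc3c(c(C)c1O2)C(=O)CC(C)(C)O3
F7 | step 13 | 5-bromomollicellin A (bromine on ring A between the hydroxyl and the methyl group) | Cc1c(Br)c(O)c(C=O)c2c1C(=O)Oc1cc3c(c(C)c1O2)C(=O)CC(C)(C)O3
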